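If the starting material turned into target and nothing capped the curve, one number per flask would draw the whole run. The runs pointed that way. By 30.0 h the north-west run had reached 32.8%, more than its 0.19 equiv of second substrate and more than the 10.0% of capture agent against starting material.

| flask | starting material | second substrate | capture agent | free catalyst | remark | time |
|---|---|---|---|---|---|---|
| north-west | 0.094 M | 0.19 equiv | 9.4 mM | 2.1 mol% | run made earlier |  |
| south-west | 0.094 M | 0.68 equiv | 9.4 mM | 2.1 mol% | run made earlier |  |
| north-east | 0.094 M | 1.9 equiv | 9.4 mM | 2.1 mol% | run made earlier |  |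
| larch | 0.094 M | 0.250 equiv | 9.40 mM | 2.1 mol% |  | 2.5 d |
| maple | 0.094 M | 0.500 equiv | 9.40 mM | 2.1 mol% |  | 2.5 d |
| oak | 0.094 M | 1.00 equiv | 9.40 mM | 2.1 mol% |  | 2.5 d |
| alder | 0.094 M | 2.00 equiv | 9.40 mM | 2.1 mol% |  | 2.5 d |

- north-west (time / h: target / %): 6.00: 7.1; 12.0: 15.4; 20.0: 24.1; 25.0: 29.1; 30.0: 32.8
- south-west (time / h: target / %): 6.00: 8.7; 12.0: 13.2; 20.0: 21.8; 25.0: 26.9; 30.0: 30.8
- north-east (time / h: target / %): 6.00: 8.0; 12.0: 12.1; 20.0: 20.3; 25.0: 23.3; 30.0: 29.1

(scatter of a reading: 1 percentage point)

- "hardly changes" means that all values lie within two and a half points (for a concentration: within two and a half percent of the largest)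

- amount of target at the end, in percent of the starting material charged for larch, maple, oak, alder, in this order
- how the row runs (rises, then falls / hardly changes / rises all the way / falls all the way / falls, then rises)

I took each run's clock, a pseudo-first-order time constant:

clock = time / ln(charge / starting material left)

north-west: 75.5 h
north-east: 87.2 h
lengthening for each equivalent: 0.287 d

The south-west run read 81.5 h, and the straight line gave 78.8 h. I took that gap as the width of the line.

On this line I read the clock of a flask at its own equivalents:

larch: 75.9 h
alder: 87.9 h

Larch's curve started at 0.0132 h⁻¹ of the charge, and I saw no knee. My line put its crossing of half of the charge at 52.6 h. For alder the line put that crossing at 60.9 h, but the end at 2.5 d lay closer to it than the width of the line, which is 1.83 h in crossing time, so I left open on which side of the end alder would cross. Both curves were still bending slowly toward the full charge.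

My row was 54.6%, 53.8%, 52.3% and 49.5%.

The forecast gave 55%, 54%, 52% and 48%, falls all the way, lower at alder than mine, and held that “so the second substrate is a mild inhibitor (or mildly drains target)”.

The flasks gave 53.8%, 53.3%, 52.3% and 50.3%: falls all the way.

    starting material + free catalyst ⇌ catalyst intermediate A (K = 16.0 M⁻¹, k = 0.00220 M⁻¹ s⁻¹)
    catalyst intermediate A → free catalyst + target (k = 0.00280 s⁻¹)
    second substrate + free catalyst ⇌ catalyst intermediate B (K = 150 M⁻¹, k = 0.00540 M⁻¹ s⁻¹)
    catalyst intermediate B → free catalyst + second product (k = 0.00350 s⁻¹)
    catalyst intermediate A + capture agent → trapped intermediate (k = 0.00150 M⁻¹ s⁻¹)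

Read back from its end value, larch's clock was 77.7 h against the 75.9 h I had carried, and alder's was 85.8 h against 87.9 h, longer by a factor of 1.10. After 1.25 d the free catalyst stood at 87.0% of its charge in larch and 79.6% in alder, a factor of 1.09, while catalyst intermediate B stood at 1.14% and 9.52%.

(The runs are calculated for an exercise; scatter was added.)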